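## The problem

Target 19 is a flavonol (3-hydroxy-2-arylchromen-4-one) with no stereocentre, so the task is one of placement, not of configuration. Ring A (C4a, C5, C6, C7, C8, C8a) has a substituent on every carbon: the chelated 5-hydroxyl, a prenyl group at C6, the 7-methoxy group, a prenyl group at C8, the ring oxygen at C8a and the carbonyl carbon at C4a. Prenylating a preformed phloroglucinol ring at carbon competes with O-alkylation, with mono- and tri-alkylation and with geminal dialkylation that destroys the arene. Three pairs of oxygens must be told apart: 7-OMe from 5-OH, 4'-OMe from 3'-OH, and the 3-hydroxyl from both. The trisubstituted prenyl alkenes do not tolerate strong Brønsted or Lewis acids (addition, chroman formation with a neighbouring phenol), hydrogenolysis or electrophilic oxidants; this excludes benzyl ethers, Friedel–Crafts chemistry after prenylation and a late oxidation at C3, so the 3-oxygen has to come in with the carbon skeleton. The enabling feature is that on ring A the oxygen-bearing carbons C5, C7 and C8a alternate with the carbon-bearing C6, C8 and C4a. This is the pattern of an acylphloroglucinol, that is, of a 3,5,7-trioxo ester folded by a Claisen reaction, in which C6 and C8 are enolizable chain carbons (C4 and C2 of the chain) and C4a is the chain methylene C6. Once O7 is methylated, the ring A ketone has a mirror plane, so ring C can close onto either ortho hydroxyl with the same result.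

## Retrosynthesis

**Ring C and the protecting groups (19 to 17).** The O1–C2 bond and the two methoxymethyl acetals are cut, which leads through the protected flavonol 18 to the o-hydroxyaryl 1,3-diketone 17. A chalcone route with oxidative closure was not chosen: a 2',6'-dioxygenated chalcone tends to give aurones, and C3 would have to be oxidized in the presence of two prenyl alkenes. In 17 the 3-oxygen is already in place as an acetal. The forward step asks only for mild acid that leaves the prenyl groups alone.

**The C2–C3 bond (17 to 16, then 12 and 15).** The bond between the alkoxy-bearing carbon and the aroyl carbon is cut by a Baker–Venkataraman transform to aryl ester 16, and the ester C–O bond is cut to ring A ketone 12 and ring B acid 15. The intramolecular acyl transfer is preferred over an intermolecular Claisen condensation with an aroyl ester because it needs no excess of the ring B piece. Since 12 is symmetric, it does not matter which of its two hydroxyls is esterified. Acid 15 comes from isovanillic acid 13, which already holds the 3'-OH/4'-OMe distinction, through the doubly protected ester 14.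

**The 7-methoxy group (12 to 11).** The O–CH3 bond is cut to the triol 11. Of its three hydroxyls, only the one para to the ketone is free of a hydrogen bond to the carbonyl, and it is the most acidic. The forward step asks for monomethylation at that oxygen with a hard methylating agent.

**Ring A (11 to 10), the key disconnection.** The ring bond between the acylated carbon and a neighbouring hydroxylated carbon (C4a–C5 of the flavonol, C6–C1 of the chain) is cut, which opens the arene to the triketo ester 10. The neighbouring cuts, C-prenylation of an acylphloroglucinol or acylation of a diprenylphloroglucinol, keep the arene and with it the C/O and over-alkylation problems. The Claisen cut turns both prenylated ring carbons into α-carbons of 1,3-dicarbonyl units, where alkylation is ordinary enolate chemistry. The forward reaction must fold the chain in the Claisen mode and not in an aldol mode, and must tolerate the acetal at C8.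

**The C6–C7 bond of the chain (10 to 6 and 9).** The chain is cut between the methylene C6 and the ketone C7, giving the diprenylated diketo ester 6 and a two-carbon acyl donor that carries the future 3-oxygen. A Weinreb amide (9) is preferred to the ester 8 as the donor. Its tetrahedral adduct persists until work-up, so the acidic product cannot quench unreacted polyanion and one equivalent of 6 suffices. The forward reaction asks for the trianion of 6 to react at its terminal carbon. Amide 9 is made from methyl glycolate 7 through 8.

**The C4–C5 bond and the prenyl groups (6 to 4 and 5, 4 to 3 and 2, 3 to 1 and 2).** The acetyl group of 6 is cut off as N-methoxy-N-methylacetamide 5, leaving the β-keto ester 4, whose only ketone α-position other than C2 is the future C4. Compound 4 is cut at the allylic C–C bond on C2 to the mono-alkylated keto ester 3 and prenyl bromide 2. Compound 3 is cut at the γ-allylic bond to methyl acetoacetate 1 and a second molecule of 2. The two alkylations are separate operations, γ first through the dianion and α second through the monoanion, each consuming one equivalent of 2. Prenylating an unsubstituted 3,5-dioxo ester chain twice would be shorter on paper but leaves three acidic carbons competing. Here each prenyl group goes to the only carbon that is nucleophilic at that moment, and the second ketone is added afterwards.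

## Roads not taken

Alternative 1: The cut runs through C8a–O1 and C4a–C4 at once. Ring A would arrive as an aryne released by CsF from the silyl triflate A2, and C2–C4 with ring B as the arylpropiolic acid A3. The carboxylate oxygen would add at C8a, the aryne carbon remote from the 5-alkoxy group, and the aryl anion at C4a would take the acyl carbon to give the hydroxyaryl ynone A1.
- Merits: the step is convergent, fluoride conditions are harmless to prenyl groups, and the alkoxy group steers the addition in the needed sense.
- Weak points: A2 is a hexasubstituted benzene that already carries both prenyl groups, so the ring A problem is moved and made harder. A1 has no oxygen at C3. Its closure can run 6-endo to the flavone or 5-exo to an aurone. The C3 hydroxylation that must follow needs an electrophilic oxidant, which the two prenyl alkenes would not survive.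
- Comparison: this road is more convergent in its key step. The chosen plan sets against it a 3-oxygen built in from methyl glycolate and a ring A precursor made from bulk acyclic esters.

Alternative 2: The cut is O1–C8a, closed by nucleophilic aromatic substitution. Ring A would start as 1,3-difluoro-5-methoxybenzene A5, be elaborated to the difluoroaryl 1,3-diketone A6, and with K2CO3 the enol oxygen would displace one of two equivalent ortho fluorides to give the 5-fluoroflavone A4.
- Merits: the symmetry makes the closure unambiguous, ring A needs no phenol protection, the closing conditions are mild and free of acid, and no polyanion is involved. In these respects it is better than the chosen plan.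
- Weak points: the acyl group must go to the position between the two fluorines and the prenyl groups to the two positions between fluorine and methoxy. This needs three ordered arene metalations, and allylation of aryl-metal species with prenyl bromide can scramble the allyl terminus. After closure, the C5 fluoride, flanked by a prenyl group and the carbonyl, must still be exchanged for hydroxyl by a second substitution with an oxygen nucleophile that the base-sensitive 3-alkoxychromone has to survive.
- Comparison: the chosen plan accepts polyanion chemistry and an air-sensitive phloroglucinol. In return every ring A oxygen is present from the start, and both prenyl groups are placed by enolate alkylation at positions that leave no choice.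

Alternative 3: The cut is C2–C3 followed by O1–C2. The symmetric ring A ketone A9 would be aroylated on oxygen, and LiN(SiMe3)2 would shift the aroyl group to the α-alkoxy carbon. Acid would then close ring C to the protected flavonol A7. A9 would be made from phloroglucinol A8 by C-acylation, double C-prenylation and O-methylation.
- Merits: it is the shortest road, roughly five steps fewer than the chosen one. Its key step is reliable chemistry that exploits the symmetry of A9. It is in fact adopted here as the endgame (steps 10 to 12; A9 is the same compound as 12 and A7 the same as 18).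
- Weak points: they lie entirely in how A9 is made. Acylating A8 with an alkoxyacetyl unit needs strongly acidic conditions that a methoxymethyl acetal does not survive, so another oxygen protecting group would have to be used and exchanged later. The double C-prenylation of an acylphloroglucinol in base gives mixtures of O-, mono-, di- and tri-alkylated and dearomatized products.
- Comparison: this road wins on step count and avoids polyanions. The chosen plan spends extra steps so that the two prenyl groups and the acid-labile acetal are never exposed to arene substitution chemistry.

Key step: step 7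

## Route

Assumption: compounds 4, 6, 10 and 17 contain enolizable stereogenic carbons and are carried as mixtures of epimers and enol tautomers. These centres are erased on aromatization or ring closure, so no configuration is assigned.

Step 1
Reactants: 1 methyl acetoacetate; 2 prenyl bromide (1-bromo-3-methylbut-2-ene)
Product: 3 methyl 7-methyl-3-oxooct-6-enoate
Conditions: NaH (1.1 equiv), THF, 0 °C; n-BuLi (1.05 equiv), 0 °C; 2 (1.0 equiv), 0 °C → rt; 1 M HCl, 0 °C
Reagents that add atoms: none
Why: Alkylation of the acetoacetate dianion takes place at the γ-carbon, the more basic and more nucleophilic site, and leaves the product as its stabilized α-enolate, which does not react further with one equivalent of bromide at this temperature. Acidic work-up protonates that enolate to the mono-prenylated β-keto ester 3.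

Step 2
Reactants: 3 methyl 7-methyl-3-oxooct-6-enoate; 2 prenyl bromide (1-bromo-3-methylbut-2-ene)
Product: 4 methyl 7-methyl-2-(3-methylbut-2-en-1-yl)-3-oxooct-6-enoate (racemic)
Conditions: NaH (1.0 equiv), THF, 0 °C; 2 (0.95 equiv), 0 °C → rt; aq. NH4Cl
Reagents that add atoms: none
Why: Acetoacetic ester alkylation: the sodium enolate of 3 is nucleophilic at carbon only at C2, and the soft allylic bromide is expected to alkylate there by direct substitution. A slight deficiency of bromide limits geminal dialkylation at C2.

Step 3
Reactants: 4 methyl 7-methyl-2-(3-methylbut-2-en-1-yl)-3-oxooct-6-enoate; 5 N-methoxy-N-methylacetamide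
Product: 6 methyl 2,4-bis(3-methylbut-2-en-1-yl)-3,5-dioxohexanoate (mixture of epimers and enol forms)
Conditions: LiN(i-Pr)2 (2.2 equiv), THF, –78 → 0 °C; 5 (1.2 equiv), –78 → 0 °C; aq. NH4Cl
Reagents that add atoms: none
Why: This is γ-acylation of a β-keto ester dianion with a Weinreb amide: the base removes the C2 proton and then a proton from C4, the only other ketone α-position, and the C4 carbanion adds to the amide. The chelated tetrahedral adduct is stable until work-up, so the acidic diketone is not formed while carbanion remains.

Step 4
Reactants: 7 methyl glycolate
Product: 8 methyl 2-(methoxymethoxy)acetate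
Conditions: MOMCl (1.3 equiv), i-Pr2NEt (1.5 equiv), CH2Cl2, 0 °C → rt
Reagents that add atoms: chloromethyl methyl ether, COCCl
Why: Standard O-alkylation of a primary alcohol with an α-chloro ether and a hindered amine base gives the methoxymethyl acetal, which is stable to all the basic steps that follow.

Step 5
Reactants: 8 methyl 2-(methoxymethoxy)acetate
Product: 9 N-methoxy-2-(methoxymethoxy)-N-methylacetamide
Conditions: MeNH(OMe)·HCl (1.5 equiv), i-PrMgCl (3.0 equiv), THF, –20 → 0 °C
Reagents that add atoms: N,O-dimethylhydroxylamine hydrochloride, CNOC.Cl
Why: Weinreb amide formation from an ester: the magnesium amide made in the flask adds to the ester and the chelated adduct stops at the amide stage.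

Step 6
Reactants: 6 methyl 2,4-bis(3-methylbut-2-en-1-yl)-3,5-dioxohexanoate; 9 N-methoxy-2-(methoxymethoxy)-N-methylacetamide
Product: 10 methyl 8-(methoxymethoxy)-2,4-bis(3-methylbut-2-en-1-yl)-3,5,7-trioxooctanoate (mixture of epimers and enol forms)
Conditions: LiN(i-Pr)2 (3.3 equiv), THF, –78 → 0 °C; 9 (1.1 equiv), –78 → –20 °C; cold aq. NH4Cl; used crude
Reagents that add atoms: none
Why: This is terminal acylation of a 1,3,5-tricarbonyl polyanion (Claisen-type acylation): three equivalents of base remove the C4 and C2 protons and then a proton of the C6 methyl group, and the last-formed, least stabilized carbanion at C6 is the one that adds to the Weinreb amide. The adduct holds until the quench, so one equivalent of 6 is enough.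

Step 7
Reactants: 10 methyl 8-(methoxymethoxy)-2,4-bis(3-methylbut-2-en-1-yl)-3,5,7-trioxooctanoate
Product: 11 2-(methoxymethoxy)-1-[2,4,6-trihydroxy-3,5-bis(3-methylbut-2-en-1-yl)phenyl]ethan-1-one
Conditions: Mg(OMe)2 (5 equiv), MeOH, 65 °C, Ar; then 1 M HCl, 0 °C
Reagents that add atoms: none
Why: Mg(OMe)2 turns the β-dicarbonyl units of 10 into magnesium-chelated enolates; the C6 enolate, between C5 and C7, adds to the ester carbonyl C1, methoxide leaves, and the cyclohexane-1,3,5-trione enolizes three times, using the hydrogens still present on the prenylated C2 and C4, to the aromatic triol 11. The closest known reaction type is the Mg(OMe)2-promoted Claisen cyclization of methyl 3,5,7-trioxoalkanoates, and of the 6-(2-oxoalkyl)-4-hydroxy-2-pyrones that open to them, to acylphloroglucinols; only the alkyl groups on C2 and C4 are new. Ring A closes in a 6-exo-trig mode at the ester carbonyl (6-enolendo or 6-enolexo, both allowed) and forms the bond that becomes C4a–C5 of the flavonol. No stereocentre is created, and the epimeric centres C2 and C4 of 10 disappear on aromatization. The step needs the Claisen mode to win over the aldol closure of C2 onto C7, the aldol closure of C8 onto C3, lactonization to a 2-pyrone and retro-Claisen cleavage by methoxide. The substrate secures this: after an aldol onto C7 the carbon C2 is quaternary, so that adduct cannot become an arene and reverts; C8 is activated by one carbonyl only and is not ionized by an alkoxide, while C3 lies between two branched, enolized carbons; a pyrone formed by lactonization is reopened by methoxide; and the ketones are masked as chelated enolates and so shielded from methoxide. Methoxide in methanol keeps C1 as the methyl ester and not as an unreactive carboxylate, and aromatization to the magnesium phenoxide is the only irreversible exit.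

Step 8
Reactants: 11 2-(methoxymethoxy)-1-[2,4,6-trihydroxy-3,5-bis(3-methylbut-2-en-1-yl)phenyl]ethan-1-one
Product: 12 1-[2,6-dihydroxy-4-methoxy-3,5-bis(3-methylbut-2-en-1-yl)phenyl]-2-(methoxymethoxy)ethan-1-one
Conditions: Me2SO4 (1.05 equiv), K2CO3 (1.1 equiv), acetone, rt
Reagents that add atoms: dimethyl sulfate, COS(=O)(=O)OC
Why: Williamson O-methylation of the most acidic phenol: the hydroxyl para to the ketone is the only one not tied up in a hydrogen bond to the carbonyl, so one equivalent of weak base ionizes it first. A hard methylating agent is expected to react at oxygen and not at the substituted ring carbons.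

Step 9
Reactants: 13 isovanillic acid (3-hydroxy-4-methoxybenzoic acid)
Product: 15 4-methoxy-3-(methoxymethoxy)benzoic acid, via methoxymethyl 4-methoxy-3-(methoxymethoxy)benzoate 14 (not isolated)
Conditions: MOMCl (2.5 equiv), i-Pr2NEt (3 equiv), CH2Cl2, 0 °C → rt; then 2 M aq. NaOH, MeOH, rt; 1 M HCl to pH 4, 0 °C
Reagents that add atoms: chloromethyl methyl ether, COCCl; sodium hydroxide, [Na+].[OH-]
Why: Both the phenol and the carboxylic acid are alkylated to the acetal and the acetal ester; saponification then cleaves only the ester, since aryl methoxymethyl ethers are stable to hydroxide.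

Step 10
Reactants: 12 1-[2,6-dihydroxy-4-methoxy-3,5-bis(3-methylbut-2-en-1-yl)phenyl]-2-(methoxymethoxy)ethan-1-one; 15 4-methoxy-3-(methoxymethoxy)benzoic acid
Product: 16 3-hydroxy-5-methoxy-2-[(methoxymethoxy)acetyl]-4,6-bis(3-methylbut-2-en-1-yl)phenyl 4-methoxy-3-(methoxymethoxy)benzoate
Conditions: 15 (1.05 equiv), EDC·HCl (1.3 equiv), DMAP (0.2 equiv), CH2Cl2, 0 °C → rt
Reagents that add atoms: none
Why: Steglich esterification through the acylpyridinium ion avoids an acid chloride and the hydrogen chloride that would endanger the acetals. The two phenols of 12 are equivalent, and after the first acylation the remaining one is held in a hydrogen bond to the ketone, which should slow a second acylation.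

Step 11
Reactants: 16 3-hydroxy-5-methoxy-2-[(methoxymethoxy)acetyl]-4,6-bis(3-methylbut-2-en-1-yl)phenyl 4-methoxy-3-(methoxymethoxy)benzoate
Product: 17 1-[2,6-dihydroxy-4-methoxy-3,5-bis(3-methylbut-2-en-1-yl)phenyl]-2-(methoxymethoxy)-3-[4-methoxy-3-(methoxymethoxy)phenyl]propane-1,3-dione (racemic; enol forms)
Conditions: LiN(SiMe3)2 (3.5 equiv), THF, –78 → 0 °C; aq. NH4Cl
Reagents that add atoms: none
Why: Baker–Venkataraman rearrangement: the base forms the phenoxide and the enolate of the α-alkoxy ketone, whose carbon attacks the neighbouring aryl ester through a six-membered cyclic transition state. Collapse to the doubly stabilized diketone enolate drives the O-to-C acyl transfer.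

Step 12
Reactants: 17 1-[2,6-dihydroxy-4-methoxy-3,5-bis(3-methylbut-2-en-1-yl)phenyl]-2-(methoxymethoxy)-3-[4-methoxy-3-(methoxymethoxy)phenyl]propane-1,3-dione
Product: 19 3,5-dihydroxy-2-(3-hydroxy-4-methoxyphenyl)-7-methoxy-6,8-bis(3-methylbut-2-en-1-yl)-4H-chromen-4-one (the target), via 3,3'-di-O-methoxymethyl flavonol 18 (not isolated)
Conditions: 3 M aq. HCl/MeOH (1:5), 50 °C
Reagents that add atoms: none
Why: Acid-catalysed cyclodehydration of the o-hydroxyaryl 1,3-diketone (hemiketal, then loss of water) closes ring C onto either of the two equivalent phenols, and the same acid solvolyses both methoxymethyl acetals. The 7-oxygen is already methylated, so the only phenol next to a prenyl group is the chelated 5-hydroxyl, which limits acid-induced chroman formation.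

## Compound list

1 | methyl acetoacetate (methyl 3-oxobutanoate) | COC(=O)CC(C)=O | starting material
2 | prenyl bromide (1-bromo-3-methylbut-2-ene) | CC(C)=CCBr | starting material
3 | methyl 7-methyl-3-oxooct-6-enoate | COC(=O)CC(=O)CCC=C(C)C | intermediate
4 | methyl 7-methyl-2-(3-methylbut-2-en-1-yl)-3-oxooct-6-enoate (racemic) | COC(=O)C(CC=C(C)C)C(=O)CCC=C(C)C | intermediate
5 | N-methoxy-N-methylacetamide | CC(=O)N(C)OC | starting material
6 | methyl 2,4-bis(3-methylbut-2-en-1-yl)-3,5-dioxohexanoate (epimers and enol forms) | COC(=O)C(CC=C(C)C)C(=O)C(CC=C(C)C)C(C)=O | intermediate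
7 | methyl glycolate (methyl 2-hydroxyacetate) | COC(=O)CO | starting material
8 | methyl 2-(methoxymethoxy)acetate | COCOCC(=O)OC | intermediate
9 | N-methoxy-2-(methoxymethoxy)-N-methylacetamide | COCOCC(=O)N(C)OC | intermediate
10 | methyl 8-(methoxymethoxy)-2,4-bis(3-methylbut-2-en-1-yl)-3,5,7-trioxooctanoate (epimers and enol forms) | COCOCC(=O)CC(=O)C(CC=C(C)C)C(=O)C(CC=C(C)C)C(=O)OC | intermediate
11 | 2-(methoxymethoxy)-1-[2,4,6-trihydroxy-3,5-bis(3-methylbut-2-en-1-yl)phenyl]ethan-1-one | COCOCC(=O)c1c(O)c(CC=C(C)C)c(O)c(CC=C(C)C)c1O | intermediate
12 | 1-[2,6-dihydroxy-4-methoxy-3,5-bis(3-methylbut-2-en-1-yl)phenyl]-2-(methoxymethoxy)ethan-1-one | COCOCC(=O)c1c(O)c(CC=C(C)C)c(OC)c(CC=C(C)C)c1O | intermediate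
13 | isovanillic acid (3-hydroxy-4-methoxybenzoic acid) | COc1ccc(C(=O)O)cc1O | starting material
14 | methoxymethyl 4-methoxy-3-(methoxymethoxy)benzoate (not isolated) | COCOC(=O)c1ccc(OC)c(OCOC)c1 | intermediate
15 | 4-methoxy-3-(methoxymethoxy)benzoic acid | COCOc1cc(C(=O)O)ccc1OC | intermediate
16 | 3-hydroxy-5-methoxy-2-[(methoxymethoxy)acetyl]-4,6-bis(3-methylbut-2-en-1-yl)phenyl 4-methoxy-3-(methoxymethoxy)benzoate | COCOCC(=O)c1c(O)c(CC=C(C)C)c(OC)c(CC=C(C)C)c1OC(=O)c1ccc(OC)c(OCOC)c1 | intermediate
17 | 1-[2,6-dihydroxy-4-methoxy-3,5-bis(3-methylbut-2-en-1-yl)phenyl]-2-(methoxymethoxy)-3-[4-methoxy-3-(methoxymethoxy)phenyl]propane-1,3-dione (racemic; enol forms) | COCOC(C(=O)c1c(O)c(CC=C(C)C)c(OC)c(CC=C(C)C)c1O)C(=O)c1ccc(OC)c(OCOC)c1 | intermediate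
18 | 5-hydroxy-7-methoxy-3-(methoxymethoxy)-2-[4-methoxy-3-(methoxymethoxy)phenyl]-6,8-bis(3-methylbut-2-en-1-yl)-4H-chromen-4-one (not isolated) | COc1ccc(-c2oc3c(CC=C(C)C)c(OC)c(CC=C(C)C)c(O)c3c(=O)c2OCOC)cc1OCOC | intermediate
19 | 3,5-dihydroxy-2-(3-hydroxy-4-methoxyphenyl)-7-methoxy-6,8-bis(3-methylbut-2-en-1-yl)-4H-chromen-4-one | COc1ccc(-c2oc3c(CC=C(C)C)c(OC)c(CC=C(C)C)c(O)c3c(=O)c2O)cc1O | target

## Step count and risks

Total: 12 steps. Longest linear sequence: 9 steps (1, 2, 3, 6, 7, 8, 10, 11, 12) from methyl acetoacetate. Steps 4 and 5 and step 9 are side branches.

**Step 7 (key step).** The chain may fold or fragment along another path. The ester carbonyl sits next to a branched carbon and may react more slowly than in the unbranched case, which gives time for retro-Claisen loss of the terminal acyl unit through methoxide attack, for lactonization that is not reopened, or for closure of C8 onto C3. The fallback moves the prenylation behind the ring closure and sets out from Weinreb amide 9. The trianion (LiN(i-Pr)2, 3 equiv) of methyl 3,5-dioxohexanoate F1, obtained from commercial triacetic acid lactone with Mg(OMe)2 in methanol, is acylated at C6 with 9 to give methyl 8-(methoxymethoxy)-3,5,7-trioxooctanoate F2. This unbranched chain is folded with Mg(OMe)2 to 2-(methoxymethoxy)-1-(2,4,6-trihydroxyphenyl)ethan-1-one F3. F3 is C-prenylated twice with prenyl bromide 2 in cold aqueous KOH, and the route is rejoined at 11. The price is the C/O and over-alkylation selectivity that the main route avoids.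

**Step 6.** The third deprotonation, at the methyl group next to two fully substituted enolate carbons, may be incomplete, or the carbanion may take a proton from the α-alkoxy amide instead of adding to it. The fallback lowers the charge that has to be built up and sets out from 6. DBU in refluxing toluene lactonizes 6 to 4-hydroxy-6-methyl-3,5-bis(3-methylbut-2-en-1-yl)pyran-2-one F4. Its dianion (LiN(i-Pr)2, 2.2 equiv; only the hydroxyl and the 6-methyl group are deprotonated) is acylated at the methyl carbon with 9 to give 4-hydroxy-6-[3-(methoxymethoxy)-2-oxopropyl]-3,5-bis(3-methylbut-2-en-1-yl)pyran-2-one F5. Mg(OMe)2 in methanol opens the lactone and the route is rejoined at 10, which under the same conditions goes on to 11.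

**Step 3.** Proton transfer from the acetamide to the hindered secondary γ-carbanion may outrun addition, so that 4 is recovered. The fallback replaces acylation by aldol addition and oxidation and sets out from 4. Its dianion adds to acetaldehyde to give methyl 5-hydroxy-2,4-bis(3-methylbut-2-en-1-yl)-3-oxohexanoate F6 (diastereomer mixture), and Dess–Martin periodinane (NaHCO3, CH2Cl2) oxidizes the secondary alcohol, rejoining the route at 6.

**Step 11.** The intramolecular transfer may stall because the ester is crowded between the ketone and a prenyl group, and the base may cleave the ester instead; the monoacylation in step 10 is a related risk. The fallback forms the C–C bond intermolecularly and sets out from 12 and 15. Acid 15 and 1,1'-carbonyldiimidazole give (imidazol-1-yl)[4-methoxy-3-(methoxymethoxy)phenyl]methanone F7. Ketone 12 is converted with LiN(SiMe3)2 (4 equiv) into its bis-phenoxide enolate and C-acylated with F7, which bypasses 16 and rejoins the route at 17.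

**Step 12.** The protic acid may add methanol, or the chelated 5-hydroxyl, across a prenyl double bond while the acetals are being cleaved. The fallback separates ring closure from deprotection and replaces protic solvolysis by a Lewis acid with a thiol trap; it sets out from 17. Sodium acetate-buffered acetic acid at 60 °C effects only the cyclodehydration, so that 18 is isolated. ZnBr2 with n-PrSH in CH2Cl2 at 0 °C then removes both methoxymethyl groups and gives 19.

## Further compounds

F1 | step 7 | methyl 3,5-dioxohexanoate | COC(=O)CC(=O)CC(C)=O
F2 | step 7 | methyl 8-(methoxymethoxy)-3,5,7-trioxooctanoate | COCOCC(=O)CC(=O)CC(=O)CC(=O)OC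
F3 | step 7 | 2-(methoxymethoxy)-1-(2,4,6-trihydroxyphenyl)ethan-1-one | COCOCC(=O)c1c(O)cc(O)cc1O
F4 | step 6 | 4-hydroxy-6-methyl-3,5-bis(3-methylbut-2-en-1-yl)pyran-2-one | Cc1oc(=O)c(CC=C(C)C)c(O)c1CC=C(C)C
F5 | step 6 | 4-hydroxy-6-[3-(methoxymethoxy)-2-oxopropyl]-3,5-bis(3-methylbut-2-en-1-yl)pyran-2-one | COCOCC(=O)Cc1oc(=O)c(CC=C(C)C)c(O)c1CC=C(C)C
F6 | step 3 | methyl 5-hydroxy-2,4-bis(3-methylbut-2-en-1-yl)-3-oxohexanoate (diastereomer mixture) | COC(=O)C(CC=C(C)C)C(=O)C(CC=C(C)C)C(C)O
F7 | step 11 | (imidazol-1-yl)[4-methoxy-3-(methoxymethoxy)phenyl]methanone | COCOc1cc(C(=O)n2ccnc2)ccc1OC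
F0 | step 12 | none | none
A1 | alternative 1 | 1-[2-hydroxy-4-methoxy-6-(methoxymethoxy)-3,5-bis(3-methylbut-2-enyl)phenyl]-3-[4-methoxy-3-(methoxymethoxy)phenyl]prop-2-yn-1-one | COCOc1cc(C#CC(=O)c2c(O)c(CC=C(C)C)c(OC)c(CC=C(C)C)c2OCOC)ccc1OC
A2 | alternative 1 | 3-methoxy-5-(methoxymethoxy)-2,4-bis(3-methylbut-2-enyl)-6-(trimethylsilyl)phenyl trifluoromethanesulfonate | COCOc1c(CC=C(C)C)c(OC)c(CC=C(C)C)c(OS(=O)(=O)C(F)(F)F)c1[Si](C)(C)C
A3 | alternative 1 | 3-[4-methoxy-3-(methoxymethoxy)phenyl]prop-2-ynoic acid | COCOc1cc(C#CC(=O)O)ccc1OC
A4 | alternative 2 | 5-fluoro-7-methoxy-3-(methoxymethoxy)-2-[4-methoxy-3-(methoxymethoxy)phenyl]-6,8-bis(3-methylbut-2-enyl)chromen-4-one | COc1ccc(-c2oc3c(CC=C(C)C)c(OC)c(CC=C(C)C)c(F)c3c(=O)c2OCOC)cc1OCOC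
A5 | alternative 2 | 1,3-difluoro-5-methoxybenzene | COc1cc(F)cc(F)c1
A6 | alternative 2 | 1-[2,6-difluoro-4-methoxy-3,5-bis(3-methylbut-2-enyl)phenyl]-2-(methoxymethoxy)-3-[4-methoxy-3-(methoxymethoxy)phenyl]propane-1,3-dione | COCOC(C(=O)c1c(F)c(CC=C(C)C)c(OC)c(CC=C(C)C)c1F)C(=O)c1ccc(OC)c(OCOC)c1
A7 | alternative 3 | 5-hydroxy-7-methoxy-3-(methoxymethoxy)-2-[4-methoxy-3-(methoxymethoxy)phenyl]-6,8-bis(3-methylbut-2-enyl)chromen-4-one | COc1ccc(-c2oc3c(CC=C(C)C)c(OC)c(CC=C(C)C)c(O)c3c(=O)c2OCOC)cc1OCOC
A8 | alternative 3 | phloroglucinol (benzene-1,3,5-triol) | Oc1cc(O)cc(O)c1
A9 | alternative 3 | 1-[2,6-dihydroxy-4-methoxy-3,5-bis(3-methylbut-2-enyl)phenyl]-2-(methoxymethoxy)ethan-1-one | COCOCC(=O)c1c(O)c(CC=C(C)C)c(OC)c(CC=C(C)C)c1O
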